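**Plan**

1. Retrosynthesis: both pyran rings are cut, each at O1–C2 and at C4–C4a, leaving the bisphenol 4,4'-[(1E,3S)-but-1-ene-1,3-diyl]bis(3-methoxyphenol) and two molecules of 3-methylbut-2-enal. The butenyl chain is then cut at its C1=C2 double bond (cross-metathesis) and at C2–C3 (hydrovinylation), so both aryl halves go back to one styrene made from 4-hydroxy-2-methoxybenzaldehyde.
2. Enabling feature: each half is a 7-methoxy-2,2-dimethyl-2H-chromene whose ring oxygen O1 (on C8a) is meta to the C7 methoxy and para to the C6 side chain. C4a is therefore the one unhindered, methoxy-activated ortho carbon of a phenol, and C4–C3–C2 with its gem-dimethyl is the chain of 3-methylbut-2-enal. Both arenes carry the same pattern, so one bisphenol can take up both pyran rings in a single operation.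
3. Forward order: silylation, Wittig methylenation, nickel-catalysed asymmetric hydrovinylation, cross-metathesis of the 3-arylbut-1-ene with a second molecule of the same styrene (chain joined), desilylation, then the twofold phenol–enal chromene annulation in which both pyran rings arise last and together.
4. Stereochemistry: the single stereocenter (S) comes from catalyst control by a chiral phosphoramidite ligand on nickel in the hydrovinylation. The E geometry comes from the cross-metathesis. The annulation creates no stereocenter and leaves the existing one alone.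

Key step: step 6

Assumption: the (Ra,Sc,Sc) antipode of the phosphoramidite ligand is taken to give the (S)-3-arylbut-1-ene, by analogy with simple vinylarenes; if the sense proves opposite, the (Sa,Rc,Rc) antipode is used with no other change.

**Step 1**
Reactants: 1 4-hydroxy-2-methoxybenzaldehyde
Product: 2 4-[(tert-butyldimethylsilyl)oxy]-2-methoxybenzaldehyde
Conditions: TBSCl, imidazole, DMF, 0 °C to rt
Reagents that add atoms: tert-butyldimethylsilyl chloride, CC(C)(C)[Si](C)(C)Cl
Why: Standard silyl ether protection of an acidic, unhindered phenol; the TBS ether should survive the ylide, the cationic nickel hydride and the ruthenium carbene, and it leaves later with fluoride without touching the alkene.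

**Step 2**
Reactants: 2 4-[(tert-butyldimethylsilyl)oxy]-2-methoxybenzaldehyde
Product: 3 tert-butyl(4-ethenyl-3-methoxyphenoxy)dimethylsilane
Conditions: Ph3PCH3Br, KN(SiMe3)2, THF, 0 °C; then 2, −78 °C to rt
Reagents that add atoms: methyltriphenylphosphonium bromide, C[P+](c1ccccc1)(c1ccccc1)c1ccccc1.[Br-]
Why: Wittig methylenation of an aryl aldehyde by the non-stabilized ylide, driven by formation of the P=O bond; no stereochemical issue arises and the alkoxide-free ylide should spare the aryl silyl ether.

**Step 3**
Reactants: 3 tert-butyl(4-ethenyl-3-methoxyphenoxy)dimethylsilane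
Product: 4 (S)-tert-butyl[4-(but-3-en-2-yl)-3-methoxyphenoxy]dimethylsilane
Conditions: C2H4 (1 atm), [(η3-C3H5)NiBr]2 (1.5 mol%), (Ra,Sc,Sc)-phosphoramidite L from (R)-1,1'-bi-2-naphthol and bis[(S)-1-phenylethyl]amine (3 mol%), Na[B(3,5-(CF3)2C6H3)4] (3.5 mol%), CH2Cl2, −70 °C
Reagents that add atoms: ethylene, C=C
Why: Nickel-catalysed asymmetric hydrovinylation of a vinylarene: the cationic nickel hydride adds in the Markovnikov sense to give an η3-benzyl nickel species, ethylene inserts at the benzylic carbon and β-hydride elimination releases the 3-arylbut-1-ene, the phosphoramidite on nickel selecting the enantiotopic face of the styrene so that the benzylic stereocenter is set as (S); the low temperature should suppress migration of the new double bond.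

**Step 4**
Reactants: 4 (S)-tert-butyl[4-(but-3-en-2-yl)-3-methoxyphenoxy]dimethylsilane; 3 tert-butyl(4-ethenyl-3-methoxyphenoxy)dimethylsilane (second molecule, 2.5 equiv)
Product: 5 (S,E)-1,3-bis{4-[(tert-butyldimethylsilyl)oxy]-2-methoxyphenyl}but-1-ene
Conditions: second-generation Hoveyda–Grubbs catalyst (H2IMes)Cl2Ru(=CH-C6H4-2-OiPr) (5 mol%), 1,4-benzoquinone (10 mol%), CH2Cl2, 40 °C, argon sweep
Reagents that add atoms: none
Why: Olefin cross-metathesis between the allylic-branched terminal alkene 4, which homodimerizes slowly, and an excess of styrene 3, driven by loss of ethylene and giving the thermodynamically favoured E-styrenyl alkene; the stereocenter only neighbours the reacting alkene, and benzoquinone should intercept the ruthenium hydrides that could move the double bond through it.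

**Step 5**
Reactants: 5 (S,E)-1,3-bis{4-[(tert-butyldimethylsilyl)oxy]-2-methoxyphenyl}but-1-ene
Product: 6 4,4'-[(1E,3S)-but-1-ene-1,3-diyl]bis(3-methoxyphenol)
Conditions: Bu4NF, AcOH, THF, 0 °C to rt
Reagents that add atoms: none
Why: Fluoride-induced desilylation of both aryl silyl ethers (strong Si–F bond), buffered by acetic acid so that no free base can shift the benzylic-allylic hydrogen; the stereocenter and the E-alkene are not involved.

**Step 6**
Reactants: 6 4,4'-[(1E,3S)-but-1-ene-1,3-diyl]bis(3-methoxyphenol); 7 3-methylbut-2-enal (4 equiv)
Product: 10 7-methoxy-6-[(1E,3S)-3-(7-methoxy-2,2-dimethyl-2H-chromen-6-yl)but-1-en-1-yl]-2,2-dimethyl-2H-chromene, via twofold benzodioxaborin 8 (not isolated), via twofold ortho-quinone methide 9 (not isolated)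
Conditions: PhB(OH)2 (2.2 equiv), AcOH, toluene, reflux, Dean–Stark
Reagents that add atoms: none
Why: Each phenol of 6 is esterified by PhB(OH)2, the boron binds the aldehyde and delivers its carbonyl carbon to an ortho carbon of the arene (C4–C4a bond) to give the 2-phenyl-4H-1,3,2-benzodioxaborin 8, which on heating with acid loses PhBO by retro-[4+2] cleavage to the ortho-quinone methide (1-oxatriene) 9, and 9 closes by oxa-6π electrocyclization with O1–C2 bond formation at the dimethyl-bearing terminus. The closest known reaction type is the phenylboronic acid-mediated condensation of phenols with α,β-unsaturated aldehydes to 2H-chromenes (a formal [3+3] annulation, known for 3-methoxyphenol and 3-methylbut-2-enal), run here on both arenes of one substrate. Each pyran ring closes by thermal disrotatory 6π electrocyclization of the cis-dienone, a six-membered closure driven by rearomatization of the arene. No stereocenter is created (C2 carries two methyl groups and the C4 center of 8 is lost on fragmentation), and the existing (S) center, which bears no leaving group and lies outside both reacting π systems, should be carried through unchanged. The step needs regioselectivity for the ortho carbon para to the methoxy group over the ortho carbon between the two oxygens: the boron tether confines attack to ortho positions, the para position is blocked by the side chain, and the carbon between OH and OMe is flanked on both sides while the other is unhindered and activated by the para methoxy group. It also needs chemoselectivity over the electron-rich styrene, which the weak acid (no protonation of the alkene) and the fast intramolecular ring closure of 9 (faster than any intermolecular hetero-Diels–Alder capture) should secure.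

**Compound list**

1 | 4-hydroxy-2-methoxybenzaldehyde | COc1cc(O)ccc1C=O | starting material
2 | 4-[(tert-butyldimethylsilyl)oxy]-2-methoxybenzaldehyde | COc1cc(O[Si](C)(C)C(C)(C)C)ccc1C=O | intermediate
3 | tert-butyl(4-ethenyl-3-methoxyphenoxy)dimethylsilane | COc1cc(O[Si](C)(C)C(C)(C)C)ccc1C=C | intermediate
4 | (S)-tert-butyl[4-(but-3-en-2-yl)-3-methoxyphenoxy]dimethylsilane | C=C[C@H](C)c1ccc(O[Si](C)(C)C(C)(C)C)cc1OC | intermediate
5 | (S,E)-1,3-bis{4-[(tert-butyldimethylsilyl)oxy]-2-methoxyphenyl}but-1-ene | COc1cc(O[Si](C)(C)C(C)(C)C)ccc1/C=C/[C@H](C)c1ccc(O[Si](C)(C)C(C)(C)C)cc1OC | intermediate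
6 | 4,4'-[(1E,3S)-but-1-ene-1,3-diyl]bis(3-methoxyphenol) | COc1cc(O)ccc1/C=C/[C@H](C)c1ccc(O)cc1OC | intermediate
7 | 3-methylbut-2-enal | CC(C)=CC=O | starting material
8 | twofold 4-(2-methylprop-1-enyl)-2-phenyl-4H-1,3,2-benzodioxaborin of 6 (not isolated; drawn with both arenes at the same stage, the two arenes reacting independently; C4 of each boron ring unassigned) | COc1cc2OB(c3ccccc3)OC(C=C(C)C)c2cc1/C=C/[C@H](C)c1cc2C(C=C(C)C)OB(c3ccccc3)Oc2cc1OC | intermediate
9 | twofold ortho-quinone methide (6-(3-methylbut-2-enylidene)cyclohexa-2,4-dienone on each ring; not isolated; drawn with both arenes at the same stage) | COC1=CC(=O)C(=CC=C(C)C)C=C1/C=C/[C@H](C)C1=CC(=CC=C(C)C)C(=O)C=C1OC | intermediate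
10 | 7-methoxy-6-[(1E,3S)-3-(7-methoxy-2,2-dimethyl-2H-chromen-6-yl)but-1-en-1-yl]-2,2-dimethyl-2H-chromene | COc1cc2c(cc1/C=C/[C@H](C)c1cc3c(cc1OC)OC(C)(C)C=C3)C=CC(C)(C)O2 | target

Total step count: 6. Longest linear sequence: 6 steps (1 to 10); styrene 3 is used twice.

**Steps most likely to fail**

Step 6 (twofold annulation). The processes that may go wrong are C-attack at the carbon between the two oxygens on one arene, stalling after the first ring, acid-promoted oligomerization of the electron-rich hydroxystyrene, and self-condensation of the enal. The fallback sets out from 6 and comes back at 10. Both phenols are O-alkylated with 3-chloro-3-methylbut-1-yne (CuCl2·2H2O cat., DBU, MeCN, 0 °C), which should give (S,E)-1,3-bis[2-methoxy-4-(2-methylbut-3-yn-2-yloxy)phenyl]but-1-ene F1. Heating F1 in N,N-diethylaniline at about 150 °C should start, on each arene, the aryl propargyl ether Claisen cascade: [3,3] shift to the unhindered ortho carbon, enolization, 1,5-hydrogen shift and oxa-6π closure through the same oxatriene 9. This should deliver 10 under neutral, boron-free conditions.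

Step 4 (cross-metathesis). The processes that may go wrong are trapping of the ruthenium carbene as a methoxy-chelated benzylidene by the ortho-methoxystyrene, slow turnover at the allylic-branched alkene, homodimerization of the styrene, and hydride-induced migration of the double bond of 4 into conjugation, which would erase the stereocenter. The fallback sets out from 4 and comes back at 5 without metathesis.
- Ozonolysis of 4 with direct borohydride reduction (O3, CH2Cl2/MeOH, −78 °C; NaBH4) should give (R)-2-{4-[(tert-butyldimethylsilyl)oxy]-2-methoxyphenyl}propan-1-ol F2. The descriptor changes only because the ligand ranks change.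
- Mitsunobu thioetherification with 1-phenyl-1H-tetrazole-5-thiol (PPh3, DIAD, THF) should give (R)-5-[(2-{4-[(tert-butyldimethylsilyl)oxy]-2-methoxyphenyl}propyl)sulfanyl]-1-phenyl-1H-tetrazole F3.
- Oxidation ((NH4)6Mo7O24·4H2O, H2O2, EtOH) should give (R)-5-[(2-{4-[(tert-butyldimethylsilyl)oxy]-2-methoxyphenyl}propyl)sulfonyl]-1-phenyl-1H-tetrazole F4.
- Julia–Kocienski olefination of F4 with aldehyde 2 (KN(SiMe3)2, DME, −60 °C to rt) should give the E-alkene 5. The stereocenter is β to the sulfonyl group and is not deprotonated.

Step 3 (hydrovinylation). The processes that may go wrong are coordination of the ortho methoxy group to the cationic nickel with loss of rate and of facial selectivity, migration of the product double bond into conjugation, and cationic oligomerization of the electron-rich styrene. The fallback sets out from 3 and comes back at 4. Copper hydride-catalysed Markovnikov hydroboration (CuCl, NaOtBu, the antipode of DTBM-SEGPHOS that gives the R boronate, HBpin, THF, rt) should give (R)-tert-butyl{3-methoxy-4-[1-(4,4,5,5-tetramethyl-1,3,2-dioxaborolan-2-yl)ethyl]phenoxy}dimethylsilane F5. Zweifel vinylation of F5 (CH2=CHMgBr, THF/DMSO; I2; NaOMe, MeOH, −78 °C to rt) moves the benzylic carbon from boron to the vinyl carbon with retention, which corresponds to (S)-4; the descriptor changes only because the ligand ranks change.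

**Further compounds**

F1 | step 6 | (S,E)-1,3-bis[2-methoxy-4-(2-methylbut-3-yn-2-yloxy)phenyl]but-1-ene | COc1cc(OC(C)(C)C#C)ccc1/C=C/[C@H](C)c1ccc(OC(C)(C)C#C)cc1OC
F2 | step 4 | (R)-2-{4-[(tert-butyldimethylsilyl)oxy]-2-methoxyphenyl}propan-1-ol | OC[C@H](C)c1ccc(O[Si](C)(C)C(C)(C)C)cc1OC
F3 | step 4 | (R)-5-[(2-{4-[(tert-butyldimethylsilyl)oxy]-2-methoxyphenyl}propyl)sulfanyl]-1-phenyl-1H-tetrazole | c1ccccc1-n1nnnc1SC[C@H](C)c1ccc(O[Si](C)(C)C(C)(C)C)cc1OC
F4 | step 4 | (R)-5-[(2-{4-[(tert-butyldimethylsilyl)oxy]-2-methoxyphenyl}propyl)sulfonyl]-1-phenyl-1H-tetrazole | O=S(=O)(C[C@H](C)c1ccc(O[Si](C)(C)C(C)(C)C)cc1OC)c1nnnn1-c1ccccc1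
F5 | step 3 | (R)-tert-butyl{3-methoxy-4-[1-(4,4,5,5-tetramethyl-1,3,2-dioxaborolan-2-yl)ethyl]phenoxy}dimethylsilane | C[C@@H](B1OC(C)(C)C(C)(C)O1)c1ccc(O[Si](C)(C)C(C)(C)C)cc1OC
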